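**Retrosynthetic overview**

1. Colupone 19 is one carbocycle, ring A (C1=O, C2 bearing the isobutyryl group, C3–OH, C4(prenyl)2, C5=O, C6(prenyl)2). Ring A is formed last by making C5–C6 and C1–C2 in one operation from the enolate of methyl 2,2-diprenylacetate 6 (C6, C1) and the enol lactone 6-isopropyl-3,3-diprenylpyran-2,4-dione 15 (C2 to C5 plus the isobutyryl group).
2. Enabling feature: in ring A the acyl carbons C1, C3, C5 alternate with the α-carbons C2, C4, C6. C2 lies between C1=O, C3–OH and the exocyclic isobutyryl C=O, so its 1,3-diketonate can serve as leaving group of the lactone opening, as ring-closing nucleophile and, as the product enolate, as thermodynamic sink. C6 is the α-carbon of a diprenylacetate enolate.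
3. The temporary pyran ring of 15 is built from diprenylmalonyl dichloride 10 and the kinetic silyl enol ether 13 of 3-methylbutan-2-one. The key step erases it, and its ring oxygen ends as the isobutyryl carbonyl oxygen.
4. Both C(prenyl)2–C(=O) units come from dimethyl 2,2-diprenylmalonate 4 (Krapcho reaction to 6; saponification and chlorination to 10).
5. Order of ring formation: pyran-2,4-dione ring (step 6), then ring A (step 7).

Key step: step 7

Remark: colupone is a tautomeric β-triketone with no stereocentre and no configured double bond. The enol of the target SMILES is one of the interconverting tautomers, so the route needs no stereocontrol and should deliver the tautomeric mixture.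

**Route**

Step 1
Reactants: 1 dimethyl malonate; 2 1-bromo-3-methylbut-2-ene (prenyl bromide)
Product: 4 dimethyl 2,2-bis(3-methylbut-2-en-1-yl)malonate, via dimethyl 2-prenylmalonate 3 (not isolated)
Conditions: NaH (2.3 equiv), 2 (2.3 equiv), THF, 0 °C to 60 °C
Reagents that add atoms: none
Why: Twofold SN2 C-alkylation of the soft malonate anion by a reactive primary allylic bromide (malonic ester alkylation) should give the gem-diprenyl diester.

Step 2
Reactants: 4 dimethyl 2,2-bis(3-methylbut-2-en-1-yl)malonate
Product: 6 methyl 5-methyl-2-(3-methylbut-2-en-1-yl)hex-4-enoate, via lithium half-ester carboxylate 5 (not isolated)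
Conditions: LiCl (2 equiv), H2O (1.5 equiv), DMSO, 150 °C
Reagents that add atoms: none
Why: Krapcho dealkoxycarbonylation, in which chloride demethylates one ester, the half-ester carboxylate loses CO2 and water protonates the ester enolate, is neutral and should leave the prenyl groups untouched.

Step 3
Reactants: 4 dimethyl 2,2-bis(3-methylbut-2-en-1-yl)malonate
Product: 8 2,2-bis(3-methylbut-2-en-1-yl)malonic acid, via dipotassium diprenylmalonate 7 (not isolated)
Conditions: KOH (6 equiv), MeOH/H2O 3:1, 70 °C; then 1 M HCl to pH 2, 0 °C
Reagents that add atoms: potassium hydroxide, [K+].[OH-]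
Why: Saponification of both methyl esters (acyl–oxygen cleavage) gives a disubstituted malonic acid that does not decarboxylate at this temperature, and the short cold acidification should spare the trisubstituted alkenes.

Step 4
Reactants: 8 2,2-bis(3-methylbut-2-en-1-yl)malonic acid
Product: 10 2,2-bis(3-methylbut-2-en-1-yl)malonyl dichloride, via half acid chloride 9 (not isolated)
Conditions: 1-chloro-N,N,2-trimethylprop-1-en-1-amine (2.2 equiv), CH2Cl2, 0 °C to 23 °C; short-path distillation
Reagents that add atoms: 1-chloro-N,N,2-trimethylprop-1-en-1-amine (Ghosez reagent), CC(C)=C(Cl)N(C)C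
Why: Acid chloride formation with the Ghosez α-chloroenamine runs under neutral conditions without free HCl, which protects the prenyl double bonds, and the product has no α-hydrogen and so cannot form a ketene.

Step 5
Reactants: 11 3-methylbutan-2-one
Product: 13 trimethyl[(3-methylbut-1-en-2-yl)oxy]silane, via lithium enolate 12 (not isolated)
Conditions: LiN(iPr)2 (1.05 equiv), THF, −78 °C; Me3SiCl, −78 °C to 23 °C
Reagents that add atoms: chlorotrimethylsilane, C[Si](C)(C)Cl
Why: Kinetic deprotonation of the methyl group by the hindered amide base followed by O-silylation should give the less substituted silyl enol ether regioselectively.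

Step 6
Reactants: 10 2,2-bis(3-methylbut-2-en-1-yl)malonyl dichloride; 13 trimethyl[(3-methylbut-1-en-2-yl)oxy]silane
Product: 15 6-(propan-2-yl)-3,3-bis(3-methylbut-2-en-1-yl)-2H-pyran-2,4(3H)-dione, via diketo acid chloride 14 (not isolated)
Conditions: 2,6-di-tert-butylpyridine (1.2 equiv), CH2Cl2, −78 °C to 23 °C, 13 added slowly to 10
Reagents that add atoms: none
Why: C-acylation of the silyl enol ether by one acid chloride group with loss of Me3SiCl, then intramolecular O-acylation of the enolised 1,3-diketone 14 by the second acid chloride group, is the known route from silyl enol ethers and malonyl dichlorides to pyranones; here the hindered pyridine takes up the HCl.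

Step 7
Reactants: 6 methyl 5-methyl-2-(3-methylbut-2-en-1-yl)hex-4-enoate; 15 6-(propan-2-yl)-3,3-bis(3-methylbut-2-en-1-yl)-2H-pyran-2,4(3H)-dione
Product: 19 colupone, via lithium ester enolate 16 (not isolated), via lithium diketonate 17 (not isolated), via lithium colupone enolate 18 (not isolated)
Conditions: 6, LiN(iPr)2 (1.05 equiv), THF, −78 °C; 15 (1.0 equiv), −78 °C to 0 °C; DMPU, 50 °C; 1 M HCl, 0 °C
Reagents that add atoms: none
Why: Proposed new method: the fully substituted ester enolate 16 should add to the lactone carbonyl C2 of 15 and the tetrahedral intermediate should collapse with expulsion of the ring oxygen as the chelated lithium 1,3-diketonate 17 (this makes the C5–C6 bond between a quaternary carbon and a carbonyl flanked by two quaternary carbons), after which the diketonate carbon of 17 attacks the methyl ester in a Dieckmann condensation that makes the C1–C2 bond and releases methoxide, which is consumed at once by the acidic β-triketone (pKa estimated near 5) to give 18. The closest known reaction types are the Fujimoto–Belleau ring transformation of enol lactones into carbocycles by carbon nucleophiles, the conversion of 3,3-dialkylpyran-2,4-diones into pyridine-2,4-diones by ammonia, the Claisen cyclisation of 3,5,7-triketo esters to acylphloroglucinols, and the alkoxide-catalysed trimerisation of dialkylketenes to hexaalkylcyclohexane-1,3,5-triones, which ends in the same Dieckmann closure between fully substituted centres. Ring A closes in a 6-(enolendo)-exo-trig mode, helped by the two gem-diprenyl carbons of the chain (Thorpe–Ingold effect); no stereocentre is formed. The step needs site selectivity in 15 for C2 over C4, C6 and the γ-hydrogen of the isopropyl group: C2 is the only carbonyl activated as an enol ester, C4 is a deactivated vinylogous ester whose adducts revert, C6 is a fully substituted β-carbon, and the enol lactone carries no acidic 1,3-dicarbonyl hydrogen that could quench 16. It also needs C- rather than O-cyclisation of 17: O-acylation and retro-additions are reversible under the lithium methoxide formed, whereas C-acylation ends irreversibly in the stabilised enolate 18.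

**Compound list**

1 | dimethyl malonate | COC(=O)CC(=O)OC | starting material
2 | 1-bromo-3-methylbut-2-ene (prenyl bromide) | CC(C)=CCBr | starting material
3 | dimethyl 2-(3-methylbut-2-en-1-yl)malonate | COC(=O)C(CC=C(C)C)C(=O)OC | intermediate
4 | dimethyl 2,2-bis(3-methylbut-2-en-1-yl)malonate | COC(=O)C(CC=C(C)C)(CC=C(C)C)C(=O)OC | intermediate
5 | lithium 2-(methoxycarbonyl)-5-methyl-2-(3-methylbut-2-en-1-yl)hex-4-enoate | COC(=O)C(CC=C(C)C)(CC=C(C)C)C(=O)[O-].[Li+] | intermediate
6 | methyl 5-methyl-2-(3-methylbut-2-en-1-yl)hex-4-enoate (methyl 2,2-diprenylacetate) | COC(=O)C(CC=C(C)C)CC=C(C)C | intermediate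
7 | dipotassium 2,2-bis(3-methylbut-2-en-1-yl)malonate | [K+].[K+].[O-]C(=O)C(CC=C(C)C)(CC=C(C)C)C(=O)[O-] | intermediate
8 | 2,2-bis(3-methylbut-2-en-1-yl)malonic acid | OC(=O)C(CC=C(C)C)(CC=C(C)C)C(=O)O | intermediate
9 | 2-(chlorocarbonyl)-5-methyl-2-(3-methylbut-2-en-1-yl)hex-4-enoic acid | OC(=O)C(CC=C(C)C)(CC=C(C)C)C(=O)Cl | intermediate
10 | 2,2-bis(3-methylbut-2-en-1-yl)malonyl dichloride | ClC(=O)C(CC=C(C)C)(CC=C(C)C)C(=O)Cl | intermediate
11 | 3-methylbutan-2-one | CC(=O)C(C)C | starting material
12 | lithium 3-methylbut-1-en-2-olate | [Li+].[O-]C(=C)C(C)C | intermediate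
13 | trimethyl[(3-methylbut-1-en-2-yl)oxy]silane | C=C(O[Si](C)(C)C)C(C)C | intermediate
14 | 6-methyl-2,2-bis(3-methylbut-2-en-1-yl)-3,5-dioxoheptanoyl chloride | CC(C)C(=O)CC(=O)C(CC=C(C)C)(CC=C(C)C)C(=O)Cl | intermediate
15 | 6-(propan-2-yl)-3,3-bis(3-methylbut-2-en-1-yl)-2H-pyran-2,4(3H)-dione | CC(C)C1=CC(=O)C(CC=C(C)C)(CC=C(C)C)C(=O)O1 | intermediate
16 | lithium 1-methoxy-5-methyl-2-(3-methylbut-2-en-1-yl)hexa-1,4-dien-1-olate | [Li+].[O-]C(OC)=C(CC=C(C)C)CC=C(C)C | intermediate
17 | lithium (Z)-enolate of methyl 8-methyl-2,2,4,4-tetrakis(3-methylbut-2-en-1-yl)-3,5,7-trioxononanoate | [Li+].CC(C)/C([O-])=C/C(=O)C(CC=C(C)C)(CC=C(C)C)C(=O)C(CC=C(C)C)(CC=C(C)C)C(=O)OC | intermediate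
18 | lithium enolate of colupone | [Li+].CC(C)C(=O)C1=C([O-])C(CC=C(C)C)(CC=C(C)C)C(=O)C(CC=C(C)C)(CC=C(C)C)C1=O | intermediate
19 | colupone, 3-hydroxy-2-(2-methylpropanoyl)-4,4,6,6-tetrakis(3-methylbut-2-en-1-yl)cyclohex-2-ene-1,5-dione | CC(C)=CCC1(CC=C(C)C)C(=O)C(C(=O)C(C)C)=C(O)C(CC=C(C)C)(CC=C(C)C)C1=O | target

**Count**

Total steps: 7. Longest linear sequence: 5 steps (steps 1, 3, 4, 6, 7).

**Steps most likely to fail**

1. Step 7 (Proposed new method). The hindered enolate may act as a base and remove the γ-hydrogen of the isopropyl group of 15 instead of attacking the congested lactone carbonyl. Alternatively, the sequence may stall at the open-chain stage, where methoxide can cleave the non-enolisable 1,3-dicarbonyl unit by retro-Claisen reaction before the ring closes. Fallback with known chemistry, setting out from 2 and coming back at 19: commercial benzene-1,3,5-triol is C-acylated with 2-methylpropanoyl chloride (AlCl3, nitrobenzene/CH2Cl2, Friedel–Crafts acylation) to give 2-methyl-1-(2,4,6-trihydroxyphenyl)propan-1-one F1. This is then exhaustively C-prenylated with an excess of 2 and NaOMe in MeOH at 0 °C, so that each of the two free ring carbons takes up two prenyl groups with dearomatisation, which should give 19 directly.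

2. Step 6. C-acylation by the neopentyl-type acid chloride may be slow, so that O-acylation of 13, acylation of both acid chloride groups by two molecules of 13, or addition of unscavenged HCl to the prenyl double bonds competes. Fallback setting out from 4 and 12 and coming back at 15: crossed Claisen condensation of 4 with two equivalents of the kinetic enolate 12 (THF, −78 °C to 0 °C; the diketonate formed shields the second ester) should give methyl 6-methyl-2,2-bis(3-methylbut-2-en-1-yl)-3,5-dioxoheptanoate F2. Thermal enol lactonisation of F2 (toluene, reflux, 4 Å molecular sieves to remove methanol) should then close the pyran-2,4-dione ring of 15 without any acid chloride.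

3. Step 4. Traces of acid may add a carboxyl group or chloride across a prenyl double bond, and the half-converted diacid may condense to oligomeric anhydrides. Fallback setting out from 8 and coming back at 15: 8 is converted with 1,1'-carbonyldiimidazole (2.2 equiv, THF, 23 °C) into 1,1'-[2,2-bis(3-methylbut-2-en-1-yl)propanedioyl]bis(1H-imidazole) F3 under neutral conditions. F3 is then treated with two equivalents of the lithium enolate 12 (C-acylation of a ketone enolate by an acyl imidazole), and the resulting diketonate should close to 15 by intramolecular O-acylation with loss of imidazole on mildly acidic work-up, bypassing 10.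

**Further compounds**

F1 | step 7 | 2-methyl-1-(2,4,6-trihydroxyphenyl)propan-1-one | CC(C)C(=O)c1c(O)cc(O)cc1O
F2 | step 6 | methyl 6-methyl-2,2-bis(3-methylbut-2-en-1-yl)-3,5-dioxoheptanoate | COC(=O)C(CC=C(C)C)(CC=C(C)C)C(=O)CC(=O)C(C)C
F3 | step 4 | 1,1'-[2,2-bis(3-methylbut-2-en-1-yl)propanedioyl]bis(1H-imidazole) | O=C(n1ccnc1)C(CC=C(C)C)(CC=C(C)C)C(=O)n1ccnc1
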